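**Plan**

- Retrosynthetic cuts, in order (chromene numbering of the target): the pyran ring at C4–C4a and O1–C2, giving prenal and triphenol 14; the three MOM ethers; the CO–ring B bond; the ring A–CO bond; the ring A–CH2 bond of the prenyl group; back to 5-methoxyresorcinol.
- Forward: ring A is taken as the C2v-symmetric bis-MOM ether of 5-methoxyresorcinol. A first directed ortho-metalation places prenyl between the two OMOM groups, a second places a C2 α-keto Weinreb amide between OMOM and OMe. Ring B is joined by Weinreb ketone synthesis, the MOM groups are removed, and the pyran ring is closed last.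
- Enabling feature: the pyran atoms O1–C8a=C4a–C4=C3–C2 are a ring-closed 1-oxatriene. C4a is the one remaining C–H of phloroglucinol-type ring A (a masked cyclohexane-1,3,5-trione carbon). It is ortho to the free OH that becomes O1, para to the chelated C7–OH and ortho to C5–OMe, and the C8 prenyl group blocks the other ortho site of that OH.
- One condensation with prenal and one oxa-6π closure therefore complete the hexasubstituted ring on the unprotected precursor with no regiochemical choice.
- Stereochemistry: the target has no stereocentre; the cis C3=C4 alkene is fixed by the ring.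

Key step: step 6

Remark: compounds 1, 3, 6, 10 and 15 are assumed to be purchased. In 14 and its precursors the positions of ring A are numbered from the acyl-bearing carbon (C1).

**Route**

Step 1
Reactants: 1 5-methoxyresorcinol
Product: 2 1-methoxy-3,5-bis(methoxymethoxy)benzene
Conditions: MOMCl (2.5 equiv), i-Pr2NEt (3 equiv), CH2Cl2, 0 °C → rt
Reagents that add atoms: chloromethyl methyl ether (MOMCl), COCCl
Why: O-alkylation of the two equivalent phenols (MOM ether formation) should proceed cleanly and installs the two chelating directing groups needed for both metalations.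

Step 2
Reactants: 2 1-methoxy-3,5-bis(methoxymethoxy)benzene; 3 prenyl bromide
Product: 5 5-methoxy-1,3-bis(methoxymethoxy)-2-(3-methylbut-2-en-1-yl)benzene, via aryllithium 4 (not isolated)
Conditions: n-BuLi, THF, 0 °C; then CuI (10 mol%), 3, −78 °C → rt
Reagents that add atoms: none
Why: Directed ortho-metalation should favour the C–H flanked by two OMOM groups (OMOM outranks OMe as a director), and copper-catalysed allylic substitution of the aryllithium at the unsubstituted terminus of prenyl bromide should give the linear prenyl group.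

Step 3
Reactants: 5 5-methoxy-1,3-bis(methoxymethoxy)-2-(3-methylbut-2-en-1-yl)benzene; 6 N,N'-dimethoxy-N,N'-dimethyloxalamide
Product: 9 N-methoxy-2-[6-methoxy-2,4-bis(methoxymethoxy)-3-(3-methylbut-2-en-1-yl)phenyl]-N-methyl-2-oxoacetamide, via aryllithium 7 (not isolated), via lithium hemiaminal 8 (not isolated)
Conditions: n-BuLi, TMEDA, THF, −20 → 0 °C; then added to 6 (1.5 equiv), THF, −78 °C; H2O
Reagents that add atoms: none
Why: A second directed ortho-metalation at one of the two equivalent ring C–H (each between OMOM and OMe) followed by Weinreb-type acyl substitution on the oxalic bis-amide should stop at mono-addition, because the chelated tetrahedral lithium adduct 8 collapses to the ketone only on work-up.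

Step 4
Reactants: 9 N-methoxy-2-[6-methoxy-2,4-bis(methoxymethoxy)-3-(3-methylbut-2-en-1-yl)phenyl]-N-methyl-2-oxoacetamide; 10 1-bromo-4-(methoxymethoxy)benzene
Product: 13 1-[6-methoxy-2,4-bis(methoxymethoxy)-3-(3-methylbut-2-en-1-yl)phenyl]-2-[4-(methoxymethoxy)phenyl]ethane-1,2-dione, via arylmagnesium bromide 11 (not isolated), via magnesium hemiaminal 12 (not isolated)
Conditions: 10, Mg, THF, rt; then 9, THF, −78 → 0 °C; H2O
Reagents that add atoms: none
Why: Weinreb ketone synthesis: the aryl Grignard reagent should add to the N-methoxy-N-methylamide carbonyl, because the neighbouring ketone is shielded by its two ortho substituents (OMe and OMOM), and the chelated adduct 12 releases the 1,2-diketone on work-up.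

Step 5
Reactants: 13 1-[6-methoxy-2,4-bis(methoxymethoxy)-3-(3-methylbut-2-en-1-yl)phenyl]-2-[4-(methoxymethoxy)phenyl]ethane-1,2-dione
Product: 14 1-[2,4-dihydroxy-6-methoxy-3-(3-methylbut-2-en-1-yl)phenyl]-2-(4-hydroxyphenyl)ethane-1,2-dione
Conditions: HCl (3 M aq), MeOH, 40 °C
Reagents that add atoms: none
Why: Acid-catalysed acetal cleavage (transacetalisation to methanol) should remove all three MOM groups under conditions mild enough to leave the ortho-prenyl alkene and the non-enolisable diaryl diketone untouched.

Step 6
Reactants: 14 1-[2,4-dihydroxy-6-methoxy-3-(3-methylbut-2-en-1-yl)phenyl]-2-(4-hydroxyphenyl)ethane-1,2-dione; 15 3-methylbut-2-enal (prenal)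
Product: 18 derrisdione A, via aldol adduct 16 (not isolated), via ortho-quinone methide 17 (not isolated)
Conditions: 15 (3 equiv), pyridine, 120 °C, sealed tube
Reagents that add atoms: none
Why: Pyridine-assisted aldol-type attack of ring A through C5 (the phenol acting as the vinylogous enol of the phloroglucinol nucleus) on the aldehyde carbon of 15 should give benzylic alcohol 16, and loss of water should give ortho-quinone methide 17, a 1-oxatriene that closes by thermal disrotatory oxa-6π electrocyclisation to form the O–C(CH3)2 bond and restore the aromatic ring. The closest known reaction type is the formal [3+3] annulation (Knoevenagel-type condensation then oxa-6π electrocyclisation) of resorcinols and acylphloroglucinols with α,β-unsaturated aldehydes to 2,2-dimethyl-2H-chromenes in hot pyridine. The pyran ring is closed by 6π electrocyclisation of the (Z)-dienone and not by a 6-endo oxa-Michael addition. No stereocentre results, since the carbinol carbon of 16 is racemic and is lost on dehydration and C2 carries two methyl groups. The regioselectivity needed is secured by the substrate: C5 is the only C–H on ring A, it has only one free hydroxyl neighbour (the other neighbour is the methyl ether), and C3 is blocked by the prenyl group. The chemoselectivity needed follows from the poor carbon nucleophilicity of the para-acylphenol ring B, from the non-enolisable diketone, and from the use of a tertiary amine that cannot condense with the diketone.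

**Compound list**

1 | 5-methoxyresorcinol (5-methoxybenzene-1,3-diol) | COc1cc(O)cc(O)c1 | starting material
2 | 1-methoxy-3,5-bis(methoxymethoxy)benzene | COCOc1cc(OC)cc(OCOC)c1 | intermediate
3 | prenyl bromide (1-bromo-3-methylbut-2-ene) | CC(C)=CCBr | starting material
4 | [4-methoxy-2,6-bis(methoxymethoxy)phenyl]lithium | COCOc1cc(OC)cc(OCOC)c1[Li] | intermediate (not isolated)
5 | 5-methoxy-1,3-bis(methoxymethoxy)-2-(3-methylbut-2-en-1-yl)benzene | COCOc1cc(OC)cc(OCOC)c1CC=C(C)C | intermediate
6 | N,N'-dimethoxy-N,N'-dimethyloxalamide | CON(C)C(=O)C(=O)N(C)OC | starting material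
7 | [6-methoxy-2,4-bis(methoxymethoxy)-3-(3-methylbut-2-en-1-yl)phenyl]lithium | COCOc1cc(OC)c([Li])c(OCOC)c1CC=C(C)C | intermediate (not isolated)
8 | lithium hemiaminal: tetrahedral lithium alkoxide from addition of 7 to one amide carbonyl of 6 | COCOc1cc(OC)c(C(O[Li])(N(C)OC)C(=O)N(C)OC)c(OCOC)c1CC=C(C)C | intermediate (not isolated)
9 | N-methoxy-2-[6-methoxy-2,4-bis(methoxymethoxy)-3-(3-methylbut-2-en-1-yl)phenyl]-N-methyl-2-oxoacetamide | COCOc1cc(OC)c(C(=O)C(=O)N(C)OC)c(OCOC)c1CC=C(C)C | intermediate
10 | 1-bromo-4-(methoxymethoxy)benzene | COCOc1ccc(Br)cc1 | starting material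
11 | [4-(methoxymethoxy)phenyl]magnesium bromide | COCOc1ccc([Mg]Br)cc1 | intermediate (not isolated)
12 | magnesium hemiaminal: tetrahedral bromomagnesium alkoxide from addition of 11 to the amide carbonyl of 9 | COCOc1ccc(cc1)C(O[Mg]Br)(N(C)OC)C(=O)c1c(OC)cc(OCOC)c(CC=C(C)C)c1OCOC | intermediate (not isolated)
13 | 1-[6-methoxy-2,4-bis(methoxymethoxy)-3-(3-methylbut-2-en-1-yl)phenyl]-2-[4-(methoxymethoxy)phenyl]ethane-1,2-dione | COCOc1ccc(cc1)C(=O)C(=O)c1c(OC)cc(OCOC)c(CC=C(C)C)c1OCOC | intermediate
14 | 1-[2,4-dihydroxy-6-methoxy-3-(3-methylbut-2-en-1-yl)phenyl]-2-(4-hydroxyphenyl)ethane-1,2-dione | COc1cc(O)c(CC=C(C)C)c(O)c1C(=O)C(=O)c1ccc(O)cc1 | intermediate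
15 | 3-methylbut-2-enal (prenal) | CC(C)=CC=O | starting material
16 | aldol adduct (racemic): 14 carrying a 1-hydroxy-3-methylbut-2-en-1-yl group at C5 of ring A | COc1c(C(O)C=C(C)C)c(O)c(CC=C(C)C)c(O)c1C(=O)C(=O)c1ccc(O)cc1 | intermediate (not isolated)
17 | ortho-quinone methide: ring A of 14 as a 4-oxocyclohexadiene with an exocyclic (Z) C5=CH–CH=C(CH3)2 unit, the dienyl arm syn to the C4 carbonyl | O=C1C(CC=C(C)C)=C(O)C(C(=O)C(=O)c2ccc(O)cc2)=C(OC)/C1=C/C=C(C)C | intermediate (not isolated)
18 | derrisdione A, 1-[7-hydroxy-5-methoxy-2,2-dimethyl-8-(3-methylbut-2-en-1-yl)-2H-chromen-6-yl]-2-(4-hydroxyphenyl)ethane-1,2-dione | COc1c2c(c(CC=C(C)C)c(O)c1C(=O)C(=O)c1ccc(O)cc1)OC(C)(C)C=C2 | target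

**Count and risks**

Total step count: 6. Longest linear sequence: 6 steps (1 → 2 → 5 → 9 → 13 → 14 → 18).

Steps most likely to fail:

1. Step 6. The α-ketoacyl group may lower the carbon nucleophilicity of ring A so far that prenal self-condenses before C–C bond formation, and prolonged heating in base may degrade the ortho-hydroxy 1,2-diketone. The fallback forms the O–C bond first and the C–C bond by sigmatropic rearrangement. It sets out from 9 and returns at 18. The Grignard reagent from (4-bromophenoxy)triisopropylsilane (Mg, THF) is added to 9 to give the silyl-protected diketone F1. HCl/MeOH should remove only the two MOM groups and give the ring A diol F2. The non-chelated 4-OH is then alkylated with 3-chloro-3-methylbut-1-yne (CuCl2·2H2O cat., DBU, MeCN, 0 °C) to give the aryl 1,1-dimethylpropargyl ether F3. Heating (xylene, 140 °C) should trigger aromatic propargyl Claisen rearrangement to the only free ortho carbon, 1,5-hydrogen shift and oxa-6π electrocyclisation to give O-silyl derrisdione A F4. TBAF/AcOH in THF at 0 °C then gives 18.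

2. Step 4. The Grignard reagent may add to the ketone carbonyl instead of, or as well as, the amide carbonyl. The fallback takes the ketone down to the alcohol oxidation level and restores it afterwards. It sets out from 9 and returns at 13. NaBH4 in MeOH at 0 °C should reduce only the ketone and give the racemic α-hydroxy Weinreb amide F5. Excess 11 (2.5 equiv, THF, 0 °C) should then add to the amide through the chelated magnesium alkoxide and give the racemic benzoin F6. MnO2 in CH2Cl2 at rt oxidises F6 to 13.

3. Step 3. Lateral deprotonation at the benzylic and allylic CH2 of the prenyl group may compete with ring metalation. The fallback replaces deprotonation by halogen–metal exchange. It sets out from 5 and returns at 7. NBS in MeCN at −20 °C should brominate one of the two equivalent ring positions and give the aryl bromide F7. Bromine–lithium exchange with n-BuLi in THF at −78 °C gives aryllithium 7, which is trapped with 6 as in step 3.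

**Further compounds**

F1 | step 6 | 1-[6-methoxy-2,4-bis(methoxymethoxy)-3-(3-methylbut-2-en-1-yl)phenyl]-2-{4-[(triisopropylsilyl)oxy]phenyl}ethane-1,2-dione | CC(C)[Si](Oc1ccc(cc1)C(=O)C(=O)c1c(OC)cc(OCOC)c(CC=C(C)C)c1OCOC)(C(C)C)C(C)C
F2 | step 6 | 1-[2,4-dihydroxy-6-methoxy-3-(3-methylbut-2-en-1-yl)phenyl]-2-{4-[(triisopropylsilyl)oxy]phenyl}ethane-1,2-dione | CC(C)[Si](Oc1ccc(cc1)C(=O)C(=O)c1c(OC)cc(O)c(CC=C(C)C)c1O)(C(C)C)C(C)C
F3 | step 6 | 1-{2-hydroxy-6-methoxy-4-[(2-methylbut-3-yn-2-yl)oxy]-3-(3-methylbut-2-en-1-yl)phenyl}-2-{4-[(triisopropylsilyl)oxy]phenyl}ethane-1,2-dione | CC(C)[Si](Oc1ccc(cc1)C(=O)C(=O)c1c(OC)cc(OC(C)(C)C#C)c(CC=C(C)C)c1O)(C(C)C)C(C)C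
F4 | step 6 | 1-[7-hydroxy-5-methoxy-2,2-dimethyl-8-(3-methylbut-2-en-1-yl)-2H-chromen-6-yl]-2-{4-[(triisopropylsilyl)oxy]phenyl}ethane-1,2-dione | COc1c2c(c(CC=C(C)C)c(O)c1C(=O)C(=O)c1ccc(O[Si](C(C)C)(C(C)C)C(C)C)cc1)OC(C)(C)C=C2
F5 | step 4 | 2-hydroxy-N-methoxy-2-[6-methoxy-2,4-bis(methoxymethoxy)-3-(3-methylbut-2-en-1-yl)phenyl]-N-methylacetamide (racemic) | COCOc1cc(OC)c(C(O)C(=O)N(C)OC)c(OCOC)c1CC=C(C)C
F6 | step 4 | 2-hydroxy-2-[6-methoxy-2,4-bis(methoxymethoxy)-3-(3-methylbut-2-en-1-yl)phenyl]-1-[4-(methoxymethoxy)phenyl]ethan-1-one (racemic) | COCOc1ccc(cc1)C(=O)C(O)c1c(OC)cc(OCOC)c(CC=C(C)C)c1OCOC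
F7 | step 3 | 2-bromo-1-methoxy-3,5-bis(methoxymethoxy)-4-(3-methylbut-2-en-1-yl)benzene | COCOc1cc(OC)c(Br)c(OCOC)c1CC=C(C)C
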